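(The earlier runs and the new flask stem from a simulated flask with made-up constants.)

The cedar run at 70 °C is where I start: its target reads 19.0% at 0.833 d and 20.6% at 2.00 d, while its starting material falls from 19.7% to 3.4%. My decision for the next run is whether a slow feed or a cold start earns its place on the plate, or whether I charge everything together.

| setting | ash | cedar | larch | south | north-west | north | east |
|---|---|---|---|---|---|---|---|
| starting material | 18 mM | 18 mM | 18 mM | 18 mM | 18 mM | 18 mM | 18 mM (fed, over 12 h) |
| reagent | 14.4 mM | 9.6 mM | 22 mM | 14.4 mM (fed, over 12 h) | 14.4 mM (fed, over 12 h) | 14.4 mM | 14.4 mM |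
| capture agent | 0.36 mM | 0.36 mM | 0.36 mM | 0.360 mM | 0.360 mM | 0.360 mM | 0.360 mM |
| temperature | 55 °C | 70 °C | 55 °C |  | 70 °C |  | 70 °C |
| remark | run made earlier | run made earlier | run made earlier | the addition at 40 °C, then warmed to 70 °C; the feed brings no volume worth counting | all else is in the flask from the start; the feed brings no volume worth counting | everything together at the start at 40 °C, warmed to 70 °C at 12 h | all else is in the flask from the start; the feed brings no volume worth counting |
| time |  |  |  | 2.5 d | 2.5 d | 2.5 d | 2.5 d |

| run | time / d | target / % | starting material / % |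
|---|---|---|---|
| ash | 0.625 | 3.8 | 83.0 |
| ash | 1.25 | 8.1 | 68.1 |
| ash | 1.67 | 11.3 | 59.6 |
| ash | 2.50 | 14.8 | 45.8 |
| ash | 4.00 | 18.9 | 31.1 |
| cedar | 0.250 | 7.5 | 60.6 |
| cedar | 0.833 | 19.0 | 19.7 |
| cedar | 1.25 | 20.3 | 9.2 |
| cedar | 2.00 | 20.6 | 3.4 |
| cedar | 3.00 | 20.2 | 0 |
| larch | 0.500 | 3.1 | 86.2 |
| larch | 0.833 | 6.1 | 77.6 |
| larch | 1.67 | 11.5 | 58.7 |
| larch | 4.00 | 16.7 | 30.7 |
| larch | 6.00 | 19.8 | 18.7 |

(readings scatter by 1 percentage point)



- the best flask by amount of target, in percent of the starting material charged; "all alike" if 1.5 percentage points covers them all (south / north-west / north / east / all alike)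
- amount of target at the end, in percent of the starting material charged, south
- amount of target at the end, in percent of the starting material charged, north-west
- amount of target at the end, in percent of the starting material charged, north
- amount of target at the end, in percent of the starting material charged, east

I carry one quantity, the target share, meaning target found per starting material consumed, usually called the selectivity. Cedar's later pair gives it as 21.3%, a reading with 1 percentage point of scatter on each value. Its earlier pair gives 23.7%, but the new flasks are read at 2.5 d, nearer the later reading. I let the share carry over to 14.4 mM of reagent, since the ash and larch runs, both at 55 °C and with different reagent charges, read 28.0% and 27.8% at 1.67 d.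

Taking the loss of starting material as first order, cedar gives 1.95 d⁻¹, a half-life of 0.355 d. South and north, counting nothing for the cold hold, then spend 2.00 d at 70 °C and keep 2.02%, while north-west keeps 0.763%. East's feed enters on average at 6.00 h, so its mean stay of 2.25 d lies between theirs. My reckoning is therefore about 20.9% of target in south and north, with a spread of 0.27 points up to north-west, less than the margin of 1.5 points. I would charge as in north, everything together, and give the feed no wells.

The forecast says all alike, with 24% for south, 23.5% for north-west, 23.5% for north and 24% for east, higher than my figure, on the ground that “All flasks reach near-complete conversion”.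

The flasks give 20.1% in south, 20.0% in north-west, 20.2% in north and 20.4% in east, so the verdict is all alike.

    capture agent + open intermediate → trapped intermediate (k = 4.75 × 10⁻⁴ M⁻¹ s⁻¹, Ea = 86.0 kJ mol⁻¹)
    starting material + reagent → side product A (k = 3.76 × 10⁻⁴ M⁻¹ s⁻¹, Ea = 78.0 kJ mol⁻¹)
    open intermediate → side product C (k = 2.09 × 10⁻⁴ s⁻¹, Ea = 97.0 kJ mol⁻¹)
    reagent + open intermediate → side product B (k = 0.00261 M⁻¹ s⁻¹, Ea = 61.0 kJ mol⁻¹)
    starting material → open intermediate (k = 1.71 × 10⁻⁵ s⁻¹, Ea = 125 kJ mol⁻¹)
    starting material ⇌ target (K = 18.8, k = 4.79 × 10⁻⁶ s⁻¹, Ea = 105 kJ mol⁻¹, ΔH = 7.00 kJ mol⁻¹)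
    2 reagent → homo dimer (k = 0.00754 M⁻¹ s⁻¹, Ea = 54.0 kJ mol⁻¹)
    (constants at 70 °C)

In north-west at 0.350 d, the forward passing of starting material into open intermediate runs 3.6 times as fast as its forward passing into target, which gives target 21.9% of the forward flow through these two steps at that moment. At 2.50 d that flask holds 1.01% of its starting material and shows a target share of 20.2%, while the same north-west flask read at 15 h holds 28.7% starting material and 14.7% target, a target share of 20.6%.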